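The data are simulated with constants of no real substance.

The closed, stirred vessel held J with a little G and D, and I wanted the books on J and G at the end of each run.

in all of them: J 0.050 M; G 5 mol%

| charge | D | remark | time |
|---|---|---|---|
| dusk | 1.1 mM | run made earlier |  |
| autumn | 1.7 mM | run made earlier |  |
| spring | 1.5 mM | run made earlier |  |
| west | 1.3 mM |  | 8.0 h |
| north | 2.0 mM |  | 8.0 h |

| run | time / h | L / % | J / % |
|---|---|---|---|
| dusk | 0.667 | 3 | 90 |
| dusk | 1.33 | 8 | 78 |
| dusk | 2.50 | 22 | 60 |
| dusk | 4.00 | 27 | 44 |
| dusk | 8.00 | 44 | 15 |
| autumn | 1.50 | 6 | 78 |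
| autumn | 3.00 | 14 | 60 |
| autumn | 5.00 | 25 | 40 |
| autumn | 6.00 | 26 | 29 |
| autumn | 8.00 | 31 | 27 |
| spring | 0.667 | 2 | 87 |
| spring | 2.00 | 10 | 72 |
| spring | 4.00 | 25 | 49 |
| spring | 6.00 | 28 | 31 |
| spring | 8.00 | 36 | 19 |

(standard deviation of a reading: 2 percentage points)

1. which of the two ends with the longer chains by the average number of monomer units in a chain (chains begun, living or dead) ("neither" if they lie within 10%) (west / north / neither)
2. average number of monomer units in a chain (chains begun, living or dead) at the end, west
3. average number of monomer units in a chain (chains begun, living or dead) at the end, north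

- the average divides the monomer in chains by the number of chains begun, living and dead together
- the numbers in the tables scatter by 2 percentage points (one standard deviation)
- the earlier runs do not show the number of chains; that part of a forecast is a guess

At 8.00 h, L fell from 44% in dusk to 31% in autumn as D rose, while the part that was neither J nor L stayed between 41.0% and 45.0%. I therefore read L as monomer in chains and the missing part as a loss that ignored G. I supposed that D removes G one for one and that each remaining G begins one chain, so the chain count is g, G charged minus D charged.

The split s, L over the missing part (a selectivity factor), divided by g, read 0.767 /mM in dusk, 0.800 /mM in spring and 0.923 /mM in autumn. Pooled, this gives the split per live G, σ = 0.816 /mM. The J readings then give the first-order rate of the missing part, k = 0.108 /h.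

My ledger, with s = σg and J left = exp(−k(s + 1)t):

West: g 1.20 mM, s 0.979, J left 18.0%, L 40.6%, length 16.9

North: g 0.500 mM, s 0.408, J left 29.5%, L 20.4%, length 20.4

So I committed to north. The forecast differed and named west, with 16 for west and 11 for north, “Guessing that each D starts one chain”.

The flask gave 17.4 in west and 21.8 in north, so north ended longer.

    J + G → X + L (k = 0.00580 /M/s)
    J + X → L + X, rate k2*[X]*[J] (k = 0.0290 /M/s)
    G + D → Q (k = 5.90 /M/s)
    J → Z (k = 2.80 × 10⁻⁵ /s)

At the start of west, G reacted with D 26.4 times as fast as with J. At 8.00 h west held Q 0.00130 M and X 0.00118 M, and north held Q 0.00200 M and X 4.97 × 10⁻⁴ M, close to g in both. On a flask like west but with 0.20 M of J, G at the same loading and D unchanged, g is 8.70 mM, s is 7.10, L is 87.6% and the length 20.1. The computed flask gave L 88.3% and length 20.4.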